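The route cuts, in this order: the C5–O bond of ring A, the O1–C2 bond of ring C, the C2=C3 bond (the chalcone alkene), and the C4–C4a bond (acetyl to ring A).
The key step is possible because the C4 carbonyl oxygen of ring C lies peri to C5–H of ring A. Ru, O, C4, C4a and C5 can therefore form a five-membered metallacycle, and C5 is also para to the 8-methoxy group.
Forward: symmetric 2-methoxyresorcinol is acetylated and joined to the ring B aldehyde. Ring C is then closed, the benzyl ethers are exchanged for pivalates, C5–H is oxygenated and the esters are removed.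
Rings A and B are bought, and ring C is the only ring made. The ketone carries a single ortho hydroxyl, next to the methoxy group, so only the 8-methoxy pattern can form.
The target has no stereocentre. The only stereo-element on the way is the E alkene of the chalcone, set by E1cB elimination and consumed on ring closure.

Key step: step 8

Remark: flavone numbering is used throughout (O1, C2, C3, C4, C4a, C5 to C8, C8a for rings C and A; primed numbers for ring B). Compounds 1 and 5 are taken to be purchasable.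

Step 1
Reactants: 1 2-methoxyresorcinol (2-methoxybenzene-1,3-diol)
Product: 3 1-(2,4-dihydroxy-3-methoxyphenyl)ethan-1-one, via ketiminium chloride 2 (not isolated)
Conditions: MeCN, ZnCl2, HCl (g), Et2O, 0 °C to rt; then H2O, reflux
Reagents that add atoms: acetonitrile, CC#N; water, O; hydrogen chloride, Cl (counter-ion of 2 only)
Why: Houben-Hoesch acylation, in which ZnCl2-activated acetimidoyl chloride formed from MeCN and HCl attacks the position ortho to one hydroxyl and para to the other (the two such positions of symmetric 1 are equivalent), and the deactivated ketiminium salt resists a second acylation and is hydrolysed to the ketone in hot water.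

Step 2
Reactants: 3 1-(2,4-dihydroxy-3-methoxyphenyl)ethan-1-one
Product: 4 1-[4-(benzyloxy)-2-hydroxy-3-methoxyphenyl]ethan-1-one
Conditions: BnBr (1.0 equiv), K2CO3, acetone, reflux
Reagents that add atoms: benzyl bromide, BrCc1ccccc1
Why: Williamson ether synthesis under weak base, in which the 2-hydroxyl is hydrogen-bonded to the acetyl oxygen and flanked on both sides, so one equivalent of halide should alkylate only the more acidic and more accessible 4-phenoxide.

Step 3
Reactants: 5 2-hydroxy-4,5-dimethoxybenzaldehyde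
Product: 6 2-(benzyloxy)-4,5-dimethoxybenzaldehyde
Conditions: BnBr, K2CO3, DMF, 60 °C
Reagents that add atoms: benzyl bromide, BrCc1ccccc1
Why: Williamson ether synthesis, in which warming in DMF overcomes the hydrogen bond of the salicylaldehyde hydroxyl, and the ether prevents a phenoxide from deactivating the aldehyde in the aldol step.

Step 4
Reactants: 4 1-[4-(benzyloxy)-2-hydroxy-3-methoxyphenyl]ethan-1-one, 6 2-(benzyloxy)-4,5-dimethoxybenzaldehyde
Product: 7 (E)-1-[4-(benzyloxy)-2-hydroxy-3-methoxyphenyl]-3-[2-(benzyloxy)-4,5-dimethoxyphenyl]prop-2-en-1-one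
Conditions: KOH, EtOH/H2O, rt; then 1 M HCl
Reagents that add atoms: none
Why: Claisen-Schmidt condensation, in which the methyl ketone enolate adds to the non-enolisable aldehyde and E1cB loss of hydroxide gives the conjugated E enone under thermodynamic control, both benzyl ethers being inert to alkali.

Step 5
Reactants: 7 (E)-1-[4-(benzyloxy)-2-hydroxy-3-methoxyphenyl]-3-[2-(benzyloxy)-4,5-dimethoxyphenyl]prop-2-en-1-one
Product: 8 7-(benzyloxy)-2-[2-(benzyloxy)-4,5-dimethoxyphenyl]-8-methoxy-4H-chromen-4-one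
Conditions: I2 (10 mol %), DMSO, 130 °C
Reagents that add atoms: none
Why: Iodine-catalysed oxidative cyclisation of a 2'-hydroxychalcone, in which 6-endo attack of the only ortho hydroxyl on the iodine-activated enone forms O1–C2, loss of HI makes ring C fully unsaturated, and DMSO reoxidises HI to I2.

Step 6
Reactants: 8 7-(benzyloxy)-2-[2-(benzyloxy)-4,5-dimethoxyphenyl]-8-methoxy-4H-chromen-4-one
Product: 9 7-hydroxy-2-(2-hydroxy-4,5-dimethoxyphenyl)-8-methoxy-4H-chromen-4-one
Conditions: H2 (1 atm), 10% Pd/C, THF/MeOH, rt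
Reagents that add atoms: none
Why: Catalytic hydrogenolysis of aryl benzyl ethers, which at one atmosphere and room temperature should be much faster than reduction of the C2=C3 bond of the vinylogous ester in ring C.

Step 7
Reactants: 9 7-hydroxy-2-(2-hydroxy-4,5-dimethoxyphenyl)-8-methoxy-4H-chromen-4-one
Product: 10 2-[4,5-dimethoxy-2-(pivaloyloxy)phenyl]-8-methoxy-4-oxo-4H-chromen-7-yl pivalate
Conditions: PivCl (2.5 equiv), Et3N, 4-(dimethylamino)pyridine (cat.), CH2Cl2, 0 °C to rt
Reagents that add atoms: pivaloyl chloride, CC(C)(C)C(=O)Cl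
Why: Nucleophile-catalysed O-acylation of both phenols, giving hindered aryl esters that should withstand hot CF3CO2H, mask the phenols from the oxidant and draw electron density out of rings A and B.

Step 8
Reactants: 10 2-[4,5-dimethoxy-2-(pivaloyloxy)phenyl]-8-methoxy-4-oxo-4H-chromen-7-yl pivalate
Product: 12 2-[4,5-dimethoxy-2-(pivaloyloxy)phenyl]-5-hydroxy-8-methoxy-4-oxo-4H-chromen-7-yl pivalate, via C5 trifluoroacetate 11 (not isolated)
Conditions: [RuCl2(p-cymene)]2 (5 mol %), PhI(OCOCF3)2 (1.5 equiv), CF3CO2H/(CF3CO)2O, 80 °C; then aq. Na2S2O3/NaHCO3 work-up, rt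
Reagents that add atoms: phenyliodine bis(trifluoroacetate), O=C(OI(OC(=O)C(F)(F)F)c1ccccc1)C(F)(F)F
Why: Exchange of chloride for trifluoroacetate gives a divalent ruthenium carboxylate that binds the C4 carbonyl oxygen of 10 and cleaves the peri C5–H bond by carboxylate-assisted metalation, forming a five-membered ruthenacycle (Ru, O, C4, C4a, C5). The trivalent iodine reagent oxidises this to tetravalent ruthenium, C5–O reductive elimination releases 11 and divalent ruthenium, and the aqueous work-up hydrolyses the labile aryl trifluoroacetate to the hydrogen-bonded phenol 12. The reaction type is the ruthenium-catalysed ketone-directed ortho C–H hydroxylation of aryl ketones, which is established at C5 of flavones and chromones. No ring of the product is closed and no stereocentre is formed. The step must select C5 over C3, C6, C3' and C6': only C5–H lies within reach of the bound carbonyl, C5 is para to the 8-methoxy group and so the most electron-rich CH of ring A, and the pivalate carbonyls could reach C6 or C3' only through weaker six-membered chelates. The esters and the chromone make both rings harder to oxidise, (CF3CO)2O keeps the new oxygen masked so that the para-methoxyphenol is not carried on towards a quinone, and left-over oxidant is reduced before the phenol is set free.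

Step 9
Reactants: 12 2-[4,5-dimethoxy-2-(pivaloyloxy)phenyl]-5-hydroxy-8-methoxy-4-oxo-4H-chromen-7-yl pivalate
Product: 13 5,7-dihydroxy-2-(2-hydroxy-4,5-dimethoxyphenyl)-8-methoxy-4H-chromen-4-one (5,7,2'-trihydroxy-8,4',5'-trimethoxyflavone)
Conditions: K2CO3 (3 equiv), MeOH, Ar, rt; then 1 M HCl
Reagents that add atoms: none
Why: Base-mediated transesterification of aryl esters, in which the phenoxide leaving groups should let even hindered pivalates go at room temperature, conditions too mild to open ring C, while exclusion of air protects the electron-rich phenolate.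

Compound list
1 | 2-methoxyresorcinol | COc1c(O)cccc1O | starting material
2 | 1-(2,4-dihydroxy-3-methoxyphenyl)ethan-1-iminium chloride | CC(=[NH2+])c1ccc(O)c(OC)c1O.[Cl-] | intermediate
3 | 1-(2,4-dihydroxy-3-methoxyphenyl)ethan-1-one | CC(=O)c1ccc(O)c(OC)c1O | intermediate
4 | 1-[4-(benzyloxy)-2-hydroxy-3-methoxyphenyl]ethan-1-one | CC(=O)c1ccc(OCc2ccccc2)c(OC)c1O | intermediate
5 | 2-hydroxy-4,5-dimethoxybenzaldehyde | O=Cc1cc(OC)c(OC)cc1O | starting material
6 | 2-(benzyloxy)-4,5-dimethoxybenzaldehyde | O=Cc1cc(OC)c(OC)cc1OCc1ccccc1 | intermediate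
7 | (E)-1-[4-(benzyloxy)-2-hydroxy-3-methoxyphenyl]-3-[2-(benzyloxy)-4,5-dimethoxyphenyl]prop-2-en-1-one | COc1cc(OCc2ccccc2)c(/C=C/C(=O)c2ccc(OCc3ccccc3)c(OC)c2O)cc1OC | intermediate
8 | 7-(benzyloxy)-2-[2-(benzyloxy)-4,5-dimethoxyphenyl]-8-methoxy-4H-chromen-4-one | COc1cc(OCc2ccccc2)c(-c2cc(=O)c3ccc(OCc4ccccc4)c(OC)c3o2)cc1OC | intermediate
9 | 7-hydroxy-2-(2-hydroxy-4,5-dimethoxyphenyl)-8-methoxy-4H-chromen-4-one | COc1cc(O)c(-c2cc(=O)c3ccc(O)c(OC)c3o2)cc1OC | intermediate
10 | 2-[4,5-dimethoxy-2-(pivaloyloxy)phenyl]-8-methoxy-4-oxo-4H-chromen-7-yl pivalate | COc1cc(OC(=O)C(C)(C)C)c(-c2cc(=O)c3ccc(OC(=O)C(C)(C)C)c(OC)c3o2)cc1OC | intermediate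
11 | 2-[4,5-dimethoxy-2-(pivaloyloxy)phenyl]-8-methoxy-4-oxo-5-(trifluoroacetoxy)-4H-chromen-7-yl pivalate | COc1cc(OC(=O)C(C)(C)C)c(-c2cc(=O)c3c(OC(=O)C(F)(F)F)cc(OC(=O)C(C)(C)C)c(OC)c3o2)cc1OC | intermediate
12 | 2-[4,5-dimethoxy-2-(pivaloyloxy)phenyl]-5-hydroxy-8-methoxy-4-oxo-4H-chromen-7-yl pivalate | COc1cc(OC(=O)C(C)(C)C)c(-c2cc(=O)c3c(O)cc(OC(=O)C(C)(C)C)c(OC)c3o2)cc1OC | intermediate
13 | 5,7-dihydroxy-2-(2-hydroxy-4,5-dimethoxyphenyl)-8-methoxy-4H-chromen-4-one | COc1cc(O)c(-c2cc(=O)c3c(O)cc(O)c(OC)c3o2)cc1OC | target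

Total step count: 9. Longest linear sequence: 8 steps (1, 2, 4, 5, 6, 7, 8, 9, counted from 1).

Steps most likely to fail

**Step 8.** The trivalent iodine reagent may oxidise the dimethoxy-substituted ring B by single-electron transfer. The catalyst may also stall on the crowded substrate, or ring A may be over-oxidised once the new oxygen is in place.

The fallback buys the 5-oxygen with ring A and adds the 8-oxygen instead. It sets out from 6.
- Commercial 2',4',6'-trihydroxyacetophenone is benzylated once at its non-chelated 4'-hydroxyl (BnBr, K2CO3, acetone) to 1-[4-(benzyloxy)-2,6-dihydroxyphenyl]ethan-1-one F1.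
- Claisen-Schmidt condensation of this ketone with 6 (KOH, EtOH) should give (E)-1-[4-(benzyloxy)-2,6-dihydroxyphenyl]-3-[2-(benzyloxy)-4,5-dimethoxyphenyl]prop-2-en-1-one F2.
- I2 in DMSO closes it to 7-(benzyloxy)-2-[2-(benzyloxy)-4,5-dimethoxyphenyl]-5-hydroxy-4H-chromen-4-one F3. The two ortho hydroxyls are equivalent, so only one flavone can arise.
- Elbs persulfate oxidation (K2S2O8, aq. KOH/pyridine, rt) attacks the position para to the 5-phenoxide and gives the potassium C8 sulfate ester F4.
- Hydrolysis of F4 with warm dilute HCl gives 7-(benzyloxy)-2-[2-(benzyloxy)-4,5-dimethoxyphenyl]-5,8-dihydroxy-4H-chromen-4-one F5.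
- One equivalent of MeI with K2CO3 in acetone methylates the non-chelated 8-hydroxyl to 7-(benzyloxy)-2-[2-(benzyloxy)-4,5-dimethoxyphenyl]-5-hydroxy-8-methoxy-4H-chromen-4-one F6.
- Hydrogenolysis of both benzyl ethers (H2, 10% Pd/C) comes back to the route at 13.

**Step 5.** At 130 °C the HI formed in the flask may strip benzyl groups, and iodine may substitute the electron-rich ring B. The fallback avoids iodine and separates ring closure from oxidation.
- It sets out from 7, which is equilibrated by oxa-Michael addition (NaOAc, EtOH, reflux) to racemic 7-(benzyloxy)-2-[2-(benzyloxy)-4,5-dimethoxyphenyl]-8-methoxychroman-4-one F7.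
- Dehydrogenation with 2,3-dichloro-5,6-dicyano-1,4-benzoquinone in 1,4-dioxane at reflux removes the C2 and C3 hydrogens and comes back to the route at 8.

**Step 9.** The hindered esters may need long exposure to base. During that time ring C could open and re-close through the 5- or the 2'-oxygen, and the phenolate could be air-oxidised. The fallback changes the ester so that the last step can run under mild acid.
- It sets out from 9, which is acetylated (Ac2O, pyridine) to 2-[2-(acetyloxy)-4,5-dimethoxyphenyl]-8-methoxy-4-oxo-4H-chromen-7-yl acetate F8.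
- The ruthenium-catalysed C5–H oxygenation of step 8 is applied to F8. It passes through the C5 trifluoroacetate F9 to 2-[2-(acetyloxy)-4,5-dimethoxyphenyl]-5-hydroxy-8-methoxy-4-oxo-4H-chromen-7-yl acetate F10.
- Acid-catalysed methanolysis (catalytic AcCl in MeOH, rt) removes both acetates and comes back to the route at 13.

Further compounds
F1 | step 8 | 1-[4-(benzyloxy)-2,6-dihydroxyphenyl]ethan-1-one | CC(=O)c1c(O)cc(OCc2ccccc2)cc1O
F2 | step 8 | (E)-1-[4-(benzyloxy)-2,6-dihydroxyphenyl]-3-[2-(benzyloxy)-4,5-dimethoxyphenyl]prop-2-en-1-one | COc1cc(OCc2ccccc2)c(/C=C/C(=O)c2c(O)cc(OCc3ccccc3)cc2O)cc1OC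
F3 | step 8 | 7-(benzyloxy)-2-[2-(benzyloxy)-4,5-dimethoxyphenyl]-5-hydroxy-4H-chromen-4-one | COc1cc(OCc2ccccc2)c(-c2cc(=O)c3c(O)cc(OCc4ccccc4)cc3o2)cc1OC
F4 | step 8 | potassium 7-(benzyloxy)-2-[2-(benzyloxy)-4,5-dimethoxyphenyl]-5-hydroxy-4-oxo-4H-chromen-8-yl sulfate (potassium C8 sulfate ester) | COc1cc(OCc2ccccc2)c(-c2cc(=O)c3c(O)cc(OCc4ccccc4)c(OS(=O)(=O)[O-])c3o2)cc1OC.[K+]
F5 | step 8 | 7-(benzyloxy)-2-[2-(benzyloxy)-4,5-dimethoxyphenyl]-5,8-dihydroxy-4H-chromen-4-one | COc1cc(OCc2ccccc2)c(-c2cc(=O)c3c(O)cc(OCc4ccccc4)c(O)c3o2)cc1OC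
F6 | step 8 | 7-(benzyloxy)-2-[2-(benzyloxy)-4,5-dimethoxyphenyl]-5-hydroxy-8-methoxy-4H-chromen-4-one | COc1cc(OCc2ccccc2)c(-c2cc(=O)c3c(O)cc(OCc4ccccc4)c(OC)c3o2)cc1OC
F7 | step 5 | 7-(benzyloxy)-2-[2-(benzyloxy)-4,5-dimethoxyphenyl]-8-methoxychroman-4-one (racemic) | COc1cc(OCc2ccccc2)c(C2CC(=O)c3ccc(OCc4ccccc4)c(OC)c3O2)cc1OC
F8 | step 9 | 2-[2-(acetyloxy)-4,5-dimethoxyphenyl]-8-methoxy-4-oxo-4H-chromen-7-yl acetate | COc1cc(OC(C)=O)c(-c2cc(=O)c3ccc(OC(C)=O)c(OC)c3o2)cc1OC
F9 | step 9 | 2-[2-(acetyloxy)-4,5-dimethoxyphenyl]-8-methoxy-4-oxo-5-(trifluoroacetoxy)-4H-chromen-7-yl acetate (C5 trifluoroacetate) | COc1cc(OC(C)=O)c(-c2cc(=O)c3c(OC(=O)C(F)(F)F)cc(OC(C)=O)c(OC)c3o2)cc1OC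
F10 | step 9 | 2-[2-(acetyloxy)-4,5-dimethoxyphenyl]-5-hydroxy-8-methoxy-4-oxo-4H-chromen-7-yl acetate | COc1cc(OC(C)=O)c(-c2cc(=O)c3c(O)cc(OC(C)=O)c(OC)c3o2)cc1OC
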